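**The question.** Does a larger charge of starting material buy more target at the end of the run, or does the target it makes feed its own loss?

    catalyst intermediate A → free catalyst + target (k1 = 19 /min)
    starting material + free catalyst ⇌ catalyst intermediate A (K2 = 1.7 /M, k2 = 1500 /M/min)
    second substrate + free catalyst ⇌ catalyst intermediate B (K3 = 110 /M, k3 = 520 /M/min)
    starting material + target → side product (k4 = 0.44 /M/min)
    catalyst intermediate B → free catalyst + second product (k5 = 340 /min)

| setting | Wednesday's | Monday's | Thursday's | Tuesday's | Saturday's |
|---|---|---|---|---|---|
| starting material | 0.060 M | 0.12 M | 0.25 M | 0.50 M | 1.0 M |
| second substrate | 0.500 M | 0.500 M | 0.500 M | 0.500 M | 0.500 M |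
| free catalyst | 2.3 mM | 2.3 mM | 2.3 mM | 2.3 mM | 2.3 mM |
| time | 8.0 min | 8.0 min | 8.0 min | 8.0 min | 8.0 min |

* [target] at the end for Wednesday's, Monday's, Thursday's, Tuesday's, Saturday's, in this order
* how the row runs (hardly changes / rises, then falls / falls all the way / rises all the way / falls, then rises)

- a species is counted by the starting material in it: one side product counts as two
- "hardly changes" means that all values lie within two and a half points (for a concentration: within two and a half percent of the largest)
- run time (Wednesday's): 8.0 min

**Turned round.** For the row to keep rising to the last flask, a target molecule in Saturday's flask would have to stand a good chance of lasting the run. For it to fall from the first flask on, that molecule would have to be lost already in Wednesday's flask. So we follow one target molecule, whose fork is to wait or to meet starting material, and take one over the constant of that step times the run time, 0.284 M: the loss charge, the concentration of starting material at which the mean life of a target molecule equals the run. Saturday's charge stands 3.52 times above it, and Wednesday's at 0.211 of it, so the flasks lie on both sides.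

**Our reckoning.** Making saturates too, with a half-saturation concentration (Michaelis constant) of 0.601 M. We hold starting material at its charge and leave out the second substrate's claim on the catalyst. Making at that steady rate while losing at the loss charge's pace gives 0.0286 M, 0.0475 M, 0.0683 M, 0.0747 M and 0.0602 M, with Tuesday's figure above the others, so our row rises, then falls.

**The forecast.** The forecast gives 0.0217 M, 0.038 M, 0.06 M, 0.074 M and 0.067 M, a row that rises, then falls, holding that the loss is “minor at low loading but takes over at high loading”. Its Wednesday's figure stands below ours and its Saturday's above ours.

**The result.** The simulation gives 0.0214 M, 0.0373 M, 0.0586 M, 0.0722 M and 0.0652 M; the row rises, then falls, turning at 0.58 M, twice the loss charge, where a target molecule facing starting material held at that charge has a mean life of 3.93 min.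

**What ran when.** In Saturday's flask, second substrate was still going over to second product at 8.00 min, with 2.68% of its charge left, while catalyst intermediate A held 52.9% of the catalyst and starting material, at 68.7% of its charge, met the target as it formed. For Saturday's flask, with its charge 3.52 times the loss charge, our estimate with steady making and starting material held at its charge is that 27.6% of the target made survives, and the state of that flask at the end, each side product counted as one target lost, shows 34.7%.

Its constants were set for the occasion, and the outcome is calculated.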